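You have to decide how the reagents go in: together, or with one of them fed. Follow the substrate through the books: each entry is a fraction of its charge, and 1.80 equiv of partner goes in beside it.

| setting | north-east | north | autumn | dusk | winter | spring |
|---|---|---|---|---|---|---|
| substrate | 0.029 M | 0.058 M | 0.029 M | 0.029 M | 0.029 M | 0.029 M (fed, over 4.0 min) |
| partner | 1.8 equiv | 1.8 equiv | 1.80 equiv (fed, over 4.0 min) | 1.80 equiv (in portions, 3, over 4.0 min) | 1.80 equiv | 1.80 equiv |
| capture agent | 0.029 M | 0.029 M | 0.0290 M | 0.0290 M | 0.0290 M | 0.0290 M |
| remark | run made earlier | run made earlier | all else is in the flask from the start; the feed brings no volume worth counting | first portion at the start, last at 4.0 min | everything together at the start | all else is in the flask from the start; the feed brings no volume worth counting |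
| time |  |  | 5.0 min | 5.0 min | 5.0 min | 5.0 min |

- north-east (time / min: bis adduct / %, trapped intermediate / %): 1.33: 22.1, 2.8; 2.50: 23.5, 6.2; 4.00: 21.6, 10.3; 5.00: 21.9, 14.7
- north (time / s: bis adduct / %, trapped intermediate / %): 10.0: 9.5, 0.9; 15.0: 15.3, 0; 25.0: 22.6, 1.4; 30.0: 25.7, 0.8

(each reading ± 0.5 percentage points)

- the earlier runs were read with a standard deviation of 0.5 percentage points

- the best flask by share of bis adduct in bis adduct plus trapped intermediate; "all alike" if 1.5 percentage points covers them all (autumn / dusk / winter / spring / all alike)
- share of bis adduct in bis adduct plus trapped intermediate at the end, autumn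
- share of bis adduct in bis adduct plus trapped intermediate at the end, dusk
- share of bis adduct in bis adduct plus trapped intermediate at the end, winter
- share of bis adduct in bis adduct plus trapped intermediate at the end, spring

Open the ledger on the north-east run at 5.00 min. Bis adduct holds 21.9% of the charge. Trapped intermediate holds 14.7%. The remaining 63.4% is unread, and I book it as leftover substrate plus an intermediate pool. The two read entries behave differently. Bis adduct reads 22.1% at 1.33 min and 21.9% at the end, flat within a scatter of 0.5 points. Trapped intermediate climbs throughout. So I let the share turn on the trapped entry.

That climb is steady enough to be one number. Call it the capture time, 34.0 min: the minutes a standing pool needs to send the whole charge into the trapped entry at the north-east pace. The trapped entry is then the minutes the pool has stood, divided by the capture time.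

A feed changes those minutes. Under a steady feed the pool rises as a ramp, and the area under a ramp is a triangle. Your pool therefore counts as standing 3.00 min of the 5.0 min, and the feed costs half of its 4.0 min length. Dusk's evenly spaced portions average the same wait.

Here is my reckoning, with bis adduct held at 21.9%. Winter traps 14.7% and shares 59.8%. The fed flasks trap 8.82% and share 71.3%. The count gives the fed flasks one number, so my pick of spring among them is a judgement.

The forecast differs. It picks winter, at 61%, with autumn 56%, dusk 55% and spring 45% (30% to 60%). Its ground for spring: “Feeding substrate is worst, because partner dies before substrate arrives”.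

The flasks give autumn 68.8%, dusk 65.6%, winter 59.1% and spring 73.9%, and spring leads.

    substrate + partner → mono adduct (k = 0.580 M⁻¹ s⁻¹)
    partner + mono adduct ⇌ bis adduct (K = 19.0 M⁻¹, k = 0.640 M⁻¹ s⁻¹)
    mono adduct + capture agent → trapped intermediate (k = 0.0330 M⁻¹ s⁻¹)

The unread pool is mono adduct. In winter, the step joining partner, mono adduct and bis adduct relaxes with a half-life of 0.204 min, shorter than the 5.0 min run. Bis adduct ends at 21.2% in winter and 22.3% in spring, while trapped intermediate ends at 14.6% and 7.89%, the latter against the 8.82% reckoned. Now feed spring's substrate over 1.20 min. The pool stands 4.40 min, which traps 12.9% and shares 62.9%, and that flask gives 63.0%.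

All runs are calculated for an exercise, and the scatter is random.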